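The earlier runs and the new flask come from a simulation with made-up constants; the scatter is artificial.

Start from a leftover. At 4.00 h in Monday's run the two products you can read hold 44.4% of the starting material charged, and 55.6% is unread. Keep it in view: one step under discussion, starting material + target -> side product, takes target away, and target stands in the ratio asked.

in all of them: starting material 0.50 M
- Monday's: first nucleophile 0.90 M; second nucleophile 0.65 M; protic impurity 10 mM; the very flask that is asked about, followed so far
- Sunday's: first nucleophile 0.90 M; second nucleophile 0.65 M; protic impurity 20 mM; run made earlier
- flask: first nucleophile 0.900 M; second nucleophile 0.650 M; protic impurity 10.0 mM; time 8.0 h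

- Monday's (time / h: other capture product / %, target / %): 0.333: 17.2, 23.8; 1.00: 18.3, 26.8; 2.00: 17.8, 26.6; 3.00: 17.9, 27.1; 4.00: 18.1, 26.3
- Sunday's (time / h: other capture product / %, target / %): 0.667: 17.7, 26.2; 1.33: 17.6, 26.4; 2.50: 17.5, 26.3; 4.00: 17.9, 26.2; 8.00: 17.5, 27.1

(each reading ± 0.3 percentage points)

* share of other capture product in other capture product plus target at 1.0 min
* share of other capture product in other capture product plus target at 20 min
* share of other capture product in other capture product plus target at 8.0 h

- percent here means starting material units held: one side product counts as two
- steps under discussion: starting material -> intermediate; first nucleophile + intermediate -> target; second nucleophile + intermediate -> other capture product; intermediate -> solvolysis product; second nucleophile -> decomposed reagent; second nucleophile + protic impurity -> quenched reagent; starting material + target -> side product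

Both capture steps draw on the intermediate, so work in logarithms to base ten: the logarithm of the ratio of their rates at one moment is the logarithm of [second nucleophile]/[first nucleophile] at that moment plus the logarithm of a constant factor. A plateau ratio of products is a sum over the run, not a ratio of rates at one moment, so the factor used below is an empirical one, read against the charges. Now weigh the inputs. In the rate ratio each nucleophile concentration enters with weight one; the charge of starting material can reach the plateau ratio through the step that takes target away, so it is held at 0.50 M throughout. The protic impurity is 1.54% of Monday's second nucleophile, so removing that much shifts the logarithm by −0.00673. The factor itself has to be known well.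

Monday's readings from 1.00 h on give a product ratio of 0.675. Dividing by the charge ratio gives the apparent selectivity factor, plateau product ratio per unit of charged [second nucleophile]/[first nucleophile], 0.935, with logarithm −0.0292. Monday's share is then 40.3%, and each per cent of error in a charge moves it by 0.241 of a point. Sunday's flask, with twice the impurity, reads 39.9%.

Taking [second nucleophile] at its charge and assuming that the plateau factor holds at the start too, I commit to 40.3% at 1.0 min; the plateau itself gives me the same figure at 8.0 h. Monday's single reading at 0.333 h, 42.0%, is my figure for 20 min.

The forecast, noting “This rests on one time point”, gives 46%, 41.6% and 40.2%, higher than mine at 1.0 min.

The flask gives 40.5%, 41.2% and 40.5%, beside 40.3% from the selectivity factor and this flask's charges.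

    starting material → intermediate (k = 0.0990 /min)
    first nucleophile + intermediate → target (k = 160 /M/min)
    second nucleophile + intermediate → other capture product (k = 150 /M/min)
    intermediate → solvolysis product (k = 150 /min)
    second nucleophile → decomposed reagent (k = 0.0310 /min)
    second nucleophile + protic impurity → quenched reagent (k = 3.30 /M/min)
    starting material + target → side product (k = 0.120 /M/min)

The step from intermediate to solvolysis product leaves the share at 1.0 min unchanged. In the neighbour flask with 2.6 M of second nucleophile, the logarithms add to 0.431, a share of 73.0%, and that flask gives 73.2%.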